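**Plan**

- Retrosynthesis: the two O-methyl groups come off last. The central ring B is then raised to its quinone level and both ring-B C–O(aryl) bonds are cut at once, giving bromanil and two molecules of 2,3,5-tribromo-4-methoxyphenol.
- The phenol is cut at the C–Br bond ortho to OH and at its C–OH bond, leading back to 2,6-dibromoanisole (C–H borylation/oxidation).
- Enabling feature: in ring B the two OH groups are para to each other, as are the two Br and the two aryloxy oxygens. Ring B is therefore the hydroquinone of a 2,5-diaryloxy-3,6-dibromo-1,4-benzoquinone, and its six carbons, two carbonyl-derived oxygens and two bromines map onto bromanil, whose C–Br bonds are vinylogous acyl bromides. The inversion centre of the target lets both ethers form in one two-directional operation.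
- Forward order: terminal ring built (steps 1–2), both terminal rings joined to the core in one operation (step 3), quinone reduced (step 4), methyl ethers cleaved (step 5). No ring is formed; all eight bromines are in place before the ether bonds, so no metal-catalysed C–O coupling has to compete with C–Br bonds and no late bromination is needed.
- Stereochemistry: none to set. The only selectivity issue is regiochemical (2,5- versus 2,6-substitution on the quinone), controlled by vinylogous-ester deactivation after the first displacement.

Key step: step 3

Remark: the target has no stereocentre and no configurationally stable axis (it is centrosymmetric and achiral), so "single enantiomer" imposes no stereochemical task.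

**Step 1**
Reactants: 1 2,6-dibromoanisole; 2 bis(pinacolato)diboron (0.55 equiv)
Product: 4 3,5-dibromo-4-methoxyphenol, via arylboronic pinacol ester 3 (not isolated)
Conditions: [Ir(OMe)(cod)]2 (1.5 mol%), dtbpy (3 mol%), THF, 80 °C; then Oxone, acetone/H2O, rt
Reagents that add atoms: Oxone (potassium peroxymonosulfate), [K+].[O-]S(=O)(=O)OO
Why: Iridium-catalysed aromatic C–H borylation is sterically controlled and avoids C–H bonds ortho to substituents, so only the C4–H of 1 (the one C–H not next to Br) should react, aryl C–Br bonds are tolerated, and one-pot oxidation of the C–B bond (borylation/oxidation sequence) places the OH para to OMe.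

**Step 2**
Reactants: 4 3,5-dibromo-4-methoxyphenol
Product: 5 2,3,5-tribromo-4-methoxyphenol
Conditions: Br2 (1.0 equiv), CH2Cl2, −10 to 0 °C
Reagents that add atoms: bromine, BrBr
Why: Electrophilic aromatic bromination directed by the free OH: the only open activated positions are the two equivalent carbons ortho to OH, and the first bromine deactivates the ring, so one equivalent at low temperature should stop at the monobromide.

**Step 3**
Reactants: 5 2,3,5-tribromo-4-methoxyphenol (2.05 equiv); 6 bromanil (tetrabromo-1,4-benzoquinone, 1.0 equiv)
Product: 8 2,5-dibromo-3,6-bis(2,3,5-tribromo-4-methoxyphenoxy)-1,4-benzoquinone, via mono(aryloxy)tribromoquinone 7 (not isolated)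
Conditions: K2CO3 (anhydrous, powdered, 2.2 equiv), MeCN, 4 Å MS, 0 °C to rt, Ar, dark
Reagents that add atoms: none
Why: Each C–Br of bromanil is a vinylogous acyl bromide, so the aryloxide generated in situ adds in conjugate fashion to C(Br)=C–C=O and the resulting bromo-enolate expels bromide (addition–elimination, nucleophilic vinylic substitution). The closest known reaction type is the formation of 2,5-diaryloxy-3,6-dihalo-1,4-benzoquinones from tetrahalo-1,4-benzoquinones and aryloxides, which is known even for polyhalogenated, ortho-substituted aryloxides. No ring is closed and no stereocentre is formed; the step makes both diaryl ether C–O bonds of ring B in one two-directional operation. The selectivity needed is para (2,5) over 2,3 and 2,6: taking the aryloxy carbon of 7 as C2 and the carbonyls as C1 and C4, the aryloxy oxygen donates through C2=C3 into C4=O (vinylogous ester), which makes C3 electron-rich and weakens C4=O as the acceptor for attack at C6, so the second aryloxide should attack C5, whose acceptor is the unperturbed C1 carbonyl. In 8 both carbonyls are vinylogous esters and both remaining C–Br carbons are enol-ether β-carbons, so the weakly nucleophilic, ortho-brominated aryloxide should not go on to tri- or tetra-substitution. The electron-poor aryloxide is also a poor one-electron donor, which should suppress electron transfer to bromanil.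

**Step 4**
Reactants: 8 2,5-dibromo-3,6-bis(2,3,5-tribromo-4-methoxyphenoxy)-1,4-benzoquinone
Product: 9 2,5-dibromo-3,6-bis(2,3,5-tribromo-4-methoxyphenoxy)benzene-1,4-diol
Conditions: Na2S2O4 (4 equiv), THF/H2O, rt, Ar
Reagents that add atoms: none
Why: Dithionite reduction of a p-benzoquinone to its hydroquinone; aryl bromides, aryl methyl ethers and diaryl ethers are inert, and the reduction turns the nucleophile-sensitive vinylogous ester into a robust hexasubstituted arene before the Lewis acid step.

**Step 5**
Reactants: 9 2,5-dibromo-3,6-bis(2,3,5-tribromo-4-methoxyphenoxy)benzene-1,4-diol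
Product: 10 2,5-dibromo-3,6-bis(2,3,5-tribromo-4-hydroxyphenoxy)benzene-1,4-diol (target, CNP0163357.0)
Conditions: BBr3 (8 equiv), CH2Cl2, −78 °C to rt, Ar; then ice/H2O, wash with dilute aq. Na2S2O4
Reagents that add atoms: none
Why: Lewis-acid cleavage of aryl methyl ethers with BBr3 (bromide attacks the methyl group of the boron-complexed anisole), the standard unmasking of hydroxylated polybrominated diphenyl ethers; diaryl ether and aryl C–Br bonds are inert, excess reagent covers the two free OH groups, and the reductive wash should keep ring B at the hydroquinone level.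

**Compound list**

1 | 2,6-dibromoanisole (1,3-dibromo-2-methoxybenzene) | COc1c(Br)cccc1Br | starting material
2 | bis(pinacolato)diboron | CC1(C)OB(OC1(C)C)B1OC(C)(C)C(C)(C)O1 | starting material
3 | 2-(3,5-dibromo-4-methoxyphenyl)-4,4,5,5-tetramethyl-1,3,2-dioxaborolane | COc1c(Br)cc(cc1Br)B1OC(C)(C)C(C)(C)O1 | intermediate (not isolated)
4 | 3,5-dibromo-4-methoxyphenol | COc1c(Br)cc(O)cc1Br | intermediate
5 | 2,3,5-tribromo-4-methoxyphenol | COc1c(Br)cc(O)c(Br)c1Br | intermediate
6 | bromanil (2,3,5,6-tetrabromo-1,4-benzoquinone) | O=C1C(Br)=C(Br)C(=O)C(Br)=C1Br | starting material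
7 | 2,3,5-tribromo-6-(2,3,5-tribromo-4-methoxyphenoxy)-1,4-benzoquinone | O=C1C(Oc2cc(Br)c(OC)c(Br)c2Br)=C(Br)C(=O)C(Br)=C1Br | intermediate (not isolated)
8 | 2,5-dibromo-3,6-bis(2,3,5-tribromo-4-methoxyphenoxy)-1,4-benzoquinone | O=C1C(Oc2cc(Br)c(OC)c(Br)c2Br)=C(Br)C(=O)C(Oc3cc(Br)c(OC)c(Br)c3Br)=C1Br | intermediate
9 | 2,5-dibromo-3,6-bis(2,3,5-tribromo-4-methoxyphenoxy)benzene-1,4-diol | Oc1c(Oc2cc(Br)c(OC)c(Br)c2Br)c(Br)c(O)c(Oc3cc(Br)c(OC)c(Br)c3Br)c1Br | intermediate
10 | 2,5-dibromo-3,6-bis(2,3,5-tribromo-4-hydroxyphenoxy)benzene-1,4-diol | Oc1c(Br)cc(Oc2c(O)c(Br)c(Oc3cc(Br)c(O)c(Br)c3Br)c(O)c2Br)c(Br)c1Br | target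

**Totals**

Total step count: 5. Longest linear sequence: 5 steps (1 → 4 → 5 → 8 → 9 → 10).

**Steps most likely to fail**

1. Step 3. The second displacement may stall at the mono-ether because the ortho-brominated aryloxide is hindered and weakly nucleophilic. Electron transfer from aryloxide to bromanil, hydrolysis of C–Br bonds by carbonate and adventitious water, or leakage to the 2,6-isomer may also erode the outcome. The fallback sets out from phenol 5 and returns at quinone 8; it fixes the regiochemistry by the substitution pattern of a nitro-activated arene. Commercial 1,4-dibromo-2,5-difluorobenzene F1 would be dinitrated (fuming HNO3, oleum) to 1,4-dibromo-2,5-difluoro-3,6-dinitrobenzene F2. Nucleophilic aromatic substitution with two equivalents of 5 (K2CO3, DMF) should displace both fluorides, each ortho to a nitro group and far better nucleofuges than bromide, giving 1,4-dibromo-2,5-dinitro-3,6-bis(2,3,5-tribromo-4-methoxyphenoxy)benzene F3. Chemoselective nitro reduction (Fe, NH4Cl, EtOH/H2O) would give the p-phenylenediamine 2,5-dibromo-3,6-bis(2,3,5-tribromo-4-methoxyphenoxy)benzene-1,4-diamine F4. Oxidation with aqueous FeCl3 (p-phenylenediamine to p-benzoquinone through hydrolysis of the quinone diimine, as in the classical duroquinone preparation) should deliver 8, the two para nitro groups having served first as activators and then as masked carbonyls.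

2. Step 2. Bromination may run on to the second ortho position or stop short, leaving a mixture of di-, tri- and tetrabromides that is hard to separate. The fallback sets out from 4 and returns at 5; it replaces statistical control by directed deprotonation. Phenol 4 would be converted (ClCONEt2, NaH, THF) into 3,5-dibromo-4-methoxyphenyl diethylcarbamate F5. Directed ortho-magnesiation with TMPMgCl·LiCl (1.1 equiv, THF, −20 °C) at the C–H flanked by the carbamate and bromine would give [2,4-dibromo-6-(diethylcarbamoyloxy)-3-methoxyphenyl]magnesium chloride F6, in which only one position can be metalated per equivalent of base. Quenching with 1,2-dibromotetrachloroethane should give 2,3,5-tribromo-4-methoxyphenyl diethylcarbamate F7, and hydrolysis (KOH, EtOH/H2O, reflux, then acid) would release 5.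

3. Step 1. Borylation may be slow on the doubly brominated arene, may partly occur next to bromine, or the catalyst may insert into a C–Br bond; the boronate may also be incompletely oxidised. The fallback sets out from 1 and returns at 4 by classical arene chemistry. Nitration of 1 (HNO3, H2SO4, 0 °C) para to the methoxy group would give 2,6-dibromo-4-nitroanisole F8. Reduction (Fe, NH4Cl, EtOH/H2O) would give 3,5-dibromo-4-methoxyaniline F9. Diazotisation (NaNO2, aq. H2SO4, 0 °C) would give 3,5-dibromo-4-methoxybenzenediazonium hydrogen sulfate F10, and hydroxydediazoniation (Cu2O, Cu(NO3)2, H2O, rt) should give 4.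

**Further compounds**

F1 | step 3 | 1,4-dibromo-2,5-difluorobenzene (commercial) | Fc1cc(Br)c(F)cc1Br
F2 | step 3 | 1,4-dibromo-2,5-difluoro-3,6-dinitrobenzene | [O-][N+](=O)c1c(F)c(Br)c([N+]([O-])=O)c(F)c1Br
F3 | step 3 | 1,4-dibromo-2,5-dinitro-3,6-bis(2,3,5-tribromo-4-methoxyphenoxy)benzene | [O-][N+](=O)c1c(Oc2cc(Br)c(OC)c(Br)c2Br)c(Br)c([N+]([O-])=O)c(Oc3cc(Br)c(OC)c(Br)c3Br)c1Br
F4 | step 3 | 2,5-dibromo-3,6-bis(2,3,5-tribromo-4-methoxyphenoxy)benzene-1,4-diamine | Nc1c(Oc2cc(Br)c(OC)c(Br)c2Br)c(Br)c(N)c(Oc3cc(Br)c(OC)c(Br)c3Br)c1Br
F5 | step 2 | 3,5-dibromo-4-methoxyphenyl diethylcarbamate | CCN(CC)C(=O)Oc1cc(Br)c(OC)c(Br)c1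
F6 | step 2 | [2,4-dibromo-6-(diethylcarbamoyloxy)-3-methoxyphenyl]magnesium chloride | CCN(CC)C(=O)Oc1cc(Br)c(OC)c(Br)c1[Mg]Cl
F7 | step 2 | 2,3,5-tribromo-4-methoxyphenyl diethylcarbamate | CCN(CC)C(=O)Oc1cc(Br)c(OC)c(Br)c1Br
F8 | step 1 | 2,6-dibromo-4-nitroanisole | COc1c(Br)cc(cc1Br)[N+]([O-])=O
F9 | step 1 | 3,5-dibromo-4-methoxyaniline | COc1c(Br)cc(N)cc1Br
F10 | step 1 | 3,5-dibromo-4-methoxybenzenediazonium hydrogen sulfate | COc1c(Br)cc(cc1Br)[N+]#N.OS(=O)(=O)[O-]
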